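(The data are calculated for substances that don't exist; the scatter is artificial.)

- No earlier reading can show the ratio of isomer of the product A to target at 0.050 s, for the first reading of any earlier run comes at 10.0 s or later; the flask has to be approached from its late end.

| setting | Tuesday's | Saturday's | Sunday's | flask |
|---|---|---|---|---|
| substrate | 0.34 mM | 0.75 mM | 0.50 mM | 0.50 mM |
| catalyst | 0.083 mol% | 0.083 mol% | 0.12 mol% | 0.083 mol% |
| remark | run made earlier | run made earlier | run made earlier |  |
| time |  |  |  | 2.0 min |

- Tuesday's (time / s: isomer of the product A / %, target / %): 10.0: 33.9, 20.3; 30.0: 41.4, 23.9; 60.0: 41.8, 24.5; 80.0: 41.6, 24.4; 120: 41.6, 24.4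
- Saturday's (time / s: isomer of the product A / %, target / %): 25.0: 41.8, 24.1; 50.0: 41.0, 24.1; 80.0: 41.0, 24.2; 90.0: 41.9, 24.2; 120: 41.7, 24.2
- Sunday's (time / s: isomer of the product A / %, target / %): 10.0: 39.5, 24.5; 20.0: 41.7, 24.2; 30.0: 42.0, 23.4; 60.0: 41.8, 24.2; 120: 42.2, 24.5

(each reading ± 0.5 percentage points)

* ratio of isomer of the product A to target at 0.050 s
* ratio of isomer of the product A to target at 2.5 s
* ratio of isomer of the product A to target at 2.0 min
* which of isomer of the product A and target there is more of at 2.0 min

- The zero of the scale is a ratio of 1, no preference between the two products. The last readings of the earlier runs, pooled, give 1.72; this is the end ratio, isomer of the product A over target once the readings stop moving, and it puts isomer of the product A ahead.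
- Objection: the charges differ, so one pooled figure may hide a drift. But Tuesday's, Saturday's and Sunday's runs separately end at 1.70, 1.72 and 1.72, with each reading good to 0.5 percentage points.
- Objection: the flask may not have reached its end by 2.0 min. But Tuesday's run is flat by 60.0 s, and the flask has 1.47 times that run's catalyst concentration and a longer time, so the end ratio serves at 2.0 min.
- Objection: the end ratio need not hold early, since the selectivity factor of the first moments may differ from it. The first readings of Tuesday's and Sunday's runs, pooled, give 1.64, and this reckoning commits to that figure at 0.050 s and 2.5 s. The doubt stays, since Tuesday's run already holds 81.5% of its last isomer of the product A at 10.0 s.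
- The forecast gives 1.6, 1.65 and 1.71, with isomer of the product A ahead, and judges of the plateau: “this looks like equilibrium, or a fixed parallel split”.
- The flask gives 1.66 at 0.050 s, 1.66 at 2.5 s and 1.71 at 2.0 min, with 41.8% isomer of the product A against 24.4% target.

    substrate + catalyst ⇌ target + catalyst, rate k1*[substrate]*[catalyst] forward; the back reaction follows from the equilibrium constant (K = 1.40, k = 2.90 × 10⁵ M⁻¹ s⁻¹)
    substrate + catalyst ⇌ isomer of the product A + catalyst, rate k2*[substrate]*[catalyst] forward; the back reaction follows from the equilibrium constant (K = 2.40, k = 4.80 × 10⁵ M⁻¹ s⁻¹)
    substrate + catalyst ⇌ isomer of the product B + catalyst, rate k3*[substrate]*[catalyst] forward; the back reaction follows from the equilibrium constant (K = 0.940, k = 2.90 × 10⁶ M⁻¹ s⁻¹)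

- The rate constants of the steps from substrate to isomer of the product A and to target stand in the ratio 1.66 and their equilibrium constants in the ratio 1.71, the kinetic against the thermodynamic figure. In a further flask with 0.021 mol% catalyst, target stands at 24.4% at 2.00 min; multiplied by the end ratio 1.72, that gives 42.0% isomer of the product A, and that flask holds 41.7%.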